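The autumn run, which is the very flask asked about, reached 50% of X by 2.00 h and still stood at 52% at 6.00 h, while the winter run at 45 °C was rising at its last reading.

all flasks: G 0.59 mol%
- autumn: D 0.50 M; temperature 60 °C; the very flask that is asked about, followed so far
- winter: D 0.75 M; temperature 45 °C; run made earlier
- flask: D 0.50 M; temperature 60 °C; time 10 h

- autumn (time / h: X / %): 0.833: 28; 2.00: 50; 4.00: 52; 6.00: 52
- winter (time / min: X / %): 12.0: 4; 30.0: 8; 60.0: 16; 120: 30

(each reading ± 2 percentage points)

- removed X is counted in
- the earlier runs were read with a standard deviation of 2 percentage points
- additions bring no volume worth counting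

- grey: change nothing and wait 3.0 h more
- ochre: at 10 h take out 90% of the X then present, then wait 3.0 h
- green: at 10 h add G, 100% of the amount charged, then wait 3.0 h
- amber: at 10 h raise the temperature by 15 K, then wait 3.0 h

- X, in percent of the D first charged, at 10 h
- the remedy with the largest gain of X, or "none" below 2 percentage points (grey / ochre / green / amber / none)
- X present, with what was taken out counted in, in percent of the D first charged, after grey
- X present, with what was taken out counted in, in percent of the D first charged, after ochre

Carry that stop as one number. From the last autumn reading, L is 0.0348, and L, the split exponent, is the power of ten in the ratio of X to the rest of the D charged, once the flask has stopped.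

My reckoning takes the stop as a balance, so X is still 52% at 10 h and waiting adds nothing. Ochre takes out 46.8% of the D charged. The remaining 53.2% splits again by the same L, which gives 27.7% as X and a total of 74.5%. I count the new split as reached, since autumn came within 2 percentage points of its stop by 2.00 h, sooner than the 3.0 h allowed.

The forecast weighed “either equilibrium or a dead catalyst” and favoured equilibrium. It gave 52% now (50% to 54%), 52% after grey, and 73% after ochre (60% to 77%), lower than mine, and it chose ochre.

The flask gave 52.4% at 10 h, 52.4% after grey and 74.9% after ochre, a gain of 22 points, while green gained 0 points and amber −3.5 points.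

    D + G → Q (k = 8.90 M⁻¹ min⁻¹, Ea = 56.0 kJ mol⁻¹)
    Q → G + X (k = 2.15 min⁻¹, Ea = 79.0 kJ mol⁻¹)
    X + G ⇌ E + G, rate k3*[G]*[X] forward; the back reaction follows from the equilibrium constant (K = 0.907, k = 9.28 M⁻¹ min⁻¹, Ea = 61.0 kJ mol⁻¹, ΔH = 9.00 kJ mol⁻¹)
    (constants at 60 °C)

In the flask at 10.0 h the part that isn't X is E, 47.6% against D 0%: a second product balanced with X, which is thermodynamic control. The same charge run at 85 °C ended with X 46.8% and E 53.2%, so the split exponent of that neighbour is −0.0557, against 0.0348 from the last autumn reading.

The numbers in the tables are simulated for substances that don't exist; the scatter is artificial.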